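**Plan**
- Retrosynthetic cuts (prostanoid numbering, C1 = ester carbon, ring = C8–C12): the C12 O-acetyl bond, an extra carboxyl on C8 (traceless tert-butyl ester), C10=C11 (dehydrogenation), C7–C8 (enolate allylation), the ring bond C8–C12, C8–C9 (acetate enolate acylation), C13–C14 (epoxide alkynylation) and, in the side chain, C5=C6 (Wittig).
- Enabling feature: C12 is a quaternary, oxygen-bearing ring carbon lying 1,5 to C8 (through C9, C10, C11), and C8 is α to the C9 ketone. The only ring, the C8–C12 cyclopentanone, can therefore close by insertion of a C8 keto-ester carbene into the C12–H bond of a silylated secondary carbinol.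
- Forward: the C9–C20 chain is built from one chiral lactone and 1-heptyne, C8 is added as tert-butyl acetate, and diazo transfer followed by rhodium-carbene insertion closes the ring. The C1–C7 allylic bromide, made from the same lactone, is then joined at C8, followed by C10=C11 dehydrogenation, loss of the C8 ester, desilylation and acetylation.
- Stereochemistry: C12 and C4 both come from (S)-5-(hydroxymethyl)butyrolactone, C12 passing through the insertion with retention. C8 is set late by acid equilibration trans to the C13 chain. 14Z comes from Lindlar semi-hydrogenation and 5E from a stabilised Wittig reaction.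

Key step: step 9

Remark: the target is read as (4S,8R,12R), with the C7 and C13 chains trans across the C8–C12 bond; CIP descriptors of intermediates change where priorities change, not the spatial arrangement.

**Route**

Step 1
Reactants: 1 (S)-5-(hydroxymethyl)dihydrofuran-2(3H)-one
Product: 2 [(2S)-5-oxotetrahydrofuran-2-yl]methyl 4-methylbenzenesulfonate
Conditions: TsCl, pyridine, CH2Cl2, 0 °C to rt
Reagents that add atoms: 4-toluenesulfonyl chloride, Cc1ccc(cc1)S(Cl)(=O)=O
Why: Sulfonylation of the primary alcohol turns the future C13 into an electrophile without touching the carbinol stereocentre or the lactone.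

Step 2
Reactants: 2 [(2S)-5-oxotetrahydrofuran-2-yl]methyl 4-methylbenzenesulfonate
Product: 3 methyl 3-[(2S)-oxiran-2-yl]propanoate
Conditions: K2CO3, MeOH, 0 °C to rt
Reagents that add atoms: methanol, CO
Why: Lactone methanolysis frees the C12 alkoxide, which closes the epoxide by intramolecular Williamson displacement of the tosylate at C13, and since the C12–O bond is never broken the configuration is kept.

Step 3
Reactants: 3 methyl 3-[(2S)-oxiran-2-yl]propanoate; 4 1-heptyne
Product: 7 (5S)-5-(oct-2-yn-1-yl)dihydrofuran-2(3H)-one, via lithium heptynide 5 (not isolated), via hydroxy ester 6 (not isolated)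
Conditions: 4, n-BuLi, THF, −78 °C; BF3·OEt2; then 3, −78 °C; H2O; then TsOH (cat.), CH2Cl2, rt
Reagents that add atoms: none
Why: Yamaguchi alkynylation, in which the heptynide tempered by BF3·OEt2 opens the Lewis-acid-activated epoxide at its terminal carbon (C13) and is too weakly basic to attack the methyl ester at −78 °C, after which the γ-hydroxy ester lactonises under acid catalysis.

Step 4
Reactants: 7 (5S)-5-(oct-2-yn-1-yl)dihydrofuran-2(3H)-one
Product: 8 (5S)-5-[(2Z)-oct-2-en-1-yl]dihydrofuran-2(3H)-one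
Conditions: H2 (1 atm), Pd/CaCO3 poisoned with Pb(OAc)2 (Lindlar catalyst), quinoline, EtOAc, rt
Reagents that add atoms: none
Why: Lindlar semi-hydrogenation adds hydrogen syn on the poisoned palladium surface and should stop at the (Z)-alkene C14=C15.

Step 5
Reactants: 8 (5S)-5-[(2Z)-oct-2-en-1-yl]dihydrofuran-2(3H)-one
Product: 9 (4S,6Z)-4-hydroxy-N-methoxy-N-methyldodec-6-enamide
Conditions: MeNH(OMe)·HCl, AlMe3, CH2Cl2, 0 °C to rt
Reagents that add atoms: N,O-dimethylhydroxylamine hydrochloride, CNOC.Cl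
Why: Weinreb aminolysis of the γ-lactone by the aluminium amide formed in situ unmasks the C12 carbinol in an open chain and gives an acyl donor that accepts only one equivalent of enolate in step 7.

Step 6
Reactants: 9 (4S,6Z)-4-hydroxy-N-methoxy-N-methyldodec-6-enamide
Product: 10 (4S,6Z)-4-[(tert-butyldimethylsilyl)oxy]-N-methoxy-N-methyldodec-6-enamide
Conditions: TBSCl, imidazole, DMF, rt
Reagents that add atoms: tert-butyldimethylsilyl chloride, CC(C)(C)[Si](C)(C)Cl
Why: Silylation of the secondary alcohol, done at once to forestall relactonisation, installs a bulky electron-releasing ether that will activate the C12–H bond and offers no O–H bond to the carbene.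

Step 7
Reactants: 10 (4S,6Z)-4-[(tert-butyldimethylsilyl)oxy]-N-methoxy-N-methyldodec-6-enamide; 11 tert-butyl acetate
Product: 13 tert-butyl (6S,8Z)-6-[(tert-butyldimethylsilyl)oxy]-3-oxotetradec-8-enoate, via lithium enolate 12 (not isolated)
Conditions: 11, LiN(i-Pr)2, THF, −78 °C; then 10, −78 to −20 °C; H2O
Reagents that add atoms: none
Why: Claisen-type acylation of an ester enolate by a Weinreb amide forms the C8–C9 bond and stops cleanly at the β-ketoester; the tert-butyl ester is chosen so that the C8 carboxyl can later leave under acid.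

Step 8
Reactants: 13 tert-butyl (6S,8Z)-6-[(tert-butyldimethylsilyl)oxy]-3-oxotetradec-8-enoate
Product: 14 tert-butyl (6S,8Z)-6-[(tert-butyldimethylsilyl)oxy]-2-diazo-3-oxotetradec-8-enoate
Conditions: 4-acetamidobenzenesulfonyl azide, Et3N, MeCN, 0 °C to rt
Reagents that add atoms: 4-acetamidobenzenesulfonyl azide, CC(=O)Nc1ccc(cc1)S(=O)(=O)N=[N+]=[N-]
Why: Regitz diazo transfer to the doubly activated C8 methylene proceeds under amine base, which leaves the silyl ether and the alkene untouched.

Step 9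
Reactants: 14 tert-butyl (6S,8Z)-6-[(tert-butyldimethylsilyl)oxy]-2-diazo-3-oxotetradec-8-enoate
Product: 15 tert-butyl (5S)-5-[(tert-butyldimethylsilyl)oxy]-5-[(2Z)-oct-2-en-1-yl]-2-oxocyclopentane-1-carboxylate
Conditions: Rh2(OAc)4 (1 mol %), CH2Cl2, rt, slow addition of 14
Reagents that add atoms: none
Why: Rh2(OAc)4 (divalent rhodium) should release nitrogen from 14 and give an electrophilic keto-ester carbene at C8 that inserts into the C12–H bond in one concerted three-centre event, the well-known intramolecular carbene C–H insertion of α-diazo-β-ketoesters to cyclopentanones. The ring closes in the 1,5 mode: C8 bonds to C12 across C9, C10 and C11 through a six-membered chair-like transition state, the ring size this carbene class prefers. The new C–C bond takes the place of the C–H bond on the same face, so insertion is stereoretentive and the (S)-carbinol of 14 becomes quaternary C12 with the configuration of the target, while the C8 centre formed at the same time is enolisable and left unassigned. Site selectivity is needed against the C14=C15 alkene and the allylic C13–H: the silyloxy oxygen makes the C12 methine the most hydridic C–H, cyclopropanation would need a seven-membered ring, and allylic insertion would need a six-membered ring at a C–H bond that is electronically poor for an acceptor-substituted carbene. The bulk of the silyl group should keep the ether oxygen from trapping the carbene as an oxonium ylide, and slow addition suppresses carbene dimer.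

Step 10
Reactants: 1 (S)-5-(hydroxymethyl)dihydrofuran-2(3H)-one; 16 (triphenylphosphoranylidene)acetaldehyde
Product: 18 (2E)-3-[(2S)-5-oxotetrahydrofuran-2-yl]prop-2-enal, via lactone aldehyde 17 (not isolated)
Conditions: Dess–Martin periodinane, CH2Cl2, 0 °C to rt; then 16, rt
Reagents that add atoms: none
Why: Dess–Martin oxidation gives the configurationally fragile α-oxy aldehyde under non-basic conditions and the stabilised Wittig ylide traps it in the same flask as the (E)-enal, which fixes C5=C6 and carries the lactone stereocentre over as C4.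

Step 11
Reactants: 18 (2E)-3-[(2S)-5-oxotetrahydrofuran-2-yl]prop-2-enal
Product: 19 (5S)-5-[(1E)-3-hydroxyprop-1-en-1-yl]dihydrofuran-2(3H)-one
Conditions: NaBH4, CeCl3·7H2O, MeOH, −20 °C
Reagents that add atoms: none
Why: Luche reduction delivers hydride 1,2 to the enal and is too mild to reduce the γ-lactone.

Step 12
Reactants: 19 (5S)-5-[(1E)-3-hydroxyprop-1-en-1-yl]dihydrofuran-2(3H)-one
Product: 20 (5S)-5-[(1E)-3-[(tert-butyldimethylsilyl)oxy]prop-1-en-1-yl]dihydrofuran-2(3H)-one
Conditions: TBSCl, imidazole, CH2Cl2, rt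
Reagents that add atoms: tert-butyldimethylsilyl chloride, CC(C)(C)[Si](C)(C)Cl
Why: Silyl protection of the primary allylic alcohol (C7) ensures that only the C4 hydroxyl is acetylated once the lactone is opened.

Step 13
Reactants: 20 (5S)-5-[(1E)-3-[(tert-butyldimethylsilyl)oxy]prop-1-en-1-yl]dihydrofuran-2(3H)-one
Product: 23 methyl (4S,5E)-4-acetoxy-7-[(tert-butyldimethylsilyl)oxy]hept-5-enoate, via sodium carboxylate 21 (not isolated), via hydroxy ester 22 (not isolated)
Conditions: NaOH (1.05 equiv), MeOH–H2O, 0 °C to rt, evaporate; MeI, DMF, 0 °C; then Ac2O, pyridine, DMAP (cat.), 0 °C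
Reagents that add atoms: sodium hydroxide, [Na+].[OH-]; iodomethane, CI; acetic anhydride, CC(=O)OC(C)=O
Why: Saponification, carboxylate O-methylation and acetylation in sequence open the lactone at the acyl carbon (the C4–O bond is untouched) and cap the γ-hydroxy ester before it can relactonise.

Step 14
Reactants: 23 methyl (4S,5E)-4-acetoxy-7-[(tert-butyldimethylsilyl)oxy]hept-5-enoate
Product: 24 methyl (4S,5E)-4-acetoxy-7-bromohept-5-enoate
Conditions: Ph3PBr2, CH2Cl2, 0 °C to rt
Reagents that add atoms: triphenylphosphine dibromide, BrP(Br)(c1ccccc1)(c1ccccc1)c1ccccc1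
Why: Appel-type direct bromination of a silyl ether, in which oxygen passes from silicon to phosphorus and bromide displaces the oxyphosphonium group at primary C7 to give the more stable primary (E)-allylic bromide.

Step 15
Reactants: 15 tert-butyl (5S)-5-[(tert-butyldimethylsilyl)oxy]-5-[(2Z)-oct-2-en-1-yl]-2-oxocyclopentane-1-carboxylate; 24 methyl (4S,5E)-4-acetoxy-7-bromohept-5-enoate
Product: 25 tert-butyl (5S)-1-[(2E,4S)-4-acetoxy-7-methoxy-7-oxohept-2-en-1-yl]-5-[(tert-butyldimethylsilyl)oxy]-5-[(2Z)-oct-2-en-1-yl]-2-oxocyclopentane-1-carboxylate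
Conditions: K2CO3, acetone, rt to 50 °C
Reagents that add atoms: none
Why: SN2 C-alkylation of the β-ketoester enolate with a primary allylic bromide forms C7–C8 regiospecifically at the doubly activated carbon, the stabilised enolate should not expel the β-silyloxy group, and the C8 configuration created here is irrelevant because the ester is removed later.

Step 16
Reactants: 25 tert-butyl (5S)-1-[(2E,4S)-4-acetoxy-7-methoxy-7-oxohept-2-en-1-yl]-5-[(tert-butyldimethylsilyl)oxy]-5-[(2Z)-oct-2-en-1-yl]-2-oxocyclopentane-1-carboxylate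
Product: 27 tert-butyl (5R)-1-[(2E,4S)-4-acetoxy-7-methoxy-7-oxohept-2-en-1-yl]-5-[(tert-butyldimethylsilyl)oxy]-5-[(2Z)-oct-2-en-1-yl]-2-oxocyclopent-3-ene-1-carboxylate, via silyl enol ether 26 (not isolated)
Conditions: LiN(SiMe3)2, Me3SiCl, THF, −78 °C; then Pd(OAc)2, MeCN, rt
Reagents that add atoms: none
Why: Saegusa–Ito dehydrogenation, where quaternary C8 allows enolisation only towards C10 (the hindered amide deprotonating the ketone far faster than the esters at −78 °C) and Pd(OAc)2 (divalent palladium) then gives the C10=C11 enone by β-hydride elimination from C11.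

Step 17
Reactants: 27 tert-butyl (5R)-1-[(2E,4S)-4-acetoxy-7-methoxy-7-oxohept-2-en-1-yl]-5-[(tert-butyldimethylsilyl)oxy]-5-[(2Z)-oct-2-en-1-yl]-2-oxocyclopent-3-ene-1-carboxylate
Product: 30 methyl (4S,5E)-4-acetoxy-7-[(1R,2R)-2-[(tert-butyldimethylsilyl)oxy]-2-[(2Z)-oct-2-en-1-yl]-5-oxocyclopent-3-en-1-yl]hept-5-enoate, via β-keto acid 28 (not isolated), via dienol 29 (not isolated)
Conditions: CF3CO2H, CH2Cl2, 0 °C to rt; then toluene, 60 °C
Reagents that add atoms: none
Why: Acidolysis of the tert-butyl ester followed by β-keto acid decarboxylation avoids any base that could eliminate the C12 oxygen, and acid-mediated ketonisation of the dienol should settle C8 as the epimer with the C7 chain trans to the C13 chain, the lower-energy vicinal arrangement on the five-membered ring.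

Step 18
Reactants: 30 methyl (4S,5E)-4-acetoxy-7-[(1R,2R)-2-[(tert-butyldimethylsilyl)oxy]-2-[(2Z)-oct-2-en-1-yl]-5-oxocyclopent-3-en-1-yl]hept-5-enoate
Product: 31 methyl (4S,5E)-4-acetoxy-7-[(1R,2R)-2-hydroxy-2-[(2Z)-oct-2-en-1-yl]-5-oxocyclopent-3-en-1-yl]hept-5-enoate
Conditions: aq. HF (48%), MeCN, 0 °C to rt
Reagents that add atoms: none
Why: Acidic fluoride desilylation should cleave the tertiary silyl ether while the acetate, the methyl ester and the base-sensitive β-hydroxy enone tolerate acid.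

Step 19
Reactants: 31 methyl (4S,5E)-4-acetoxy-7-[(1R,2R)-2-hydroxy-2-[(2Z)-oct-2-en-1-yl]-5-oxocyclopent-3-en-1-yl]hept-5-enoate
Product: 32 methyl (4S,5E)-4-acetoxy-7-[(1R,2R)-2-acetoxy-2-[(2Z)-oct-2-en-1-yl]-5-oxocyclopent-3-en-1-yl]hept-5-enoate
Conditions: Ac2O, Sc(OTf)3 (cat.), MeCN, −20 °C
Reagents that add atoms: acetic anhydride, CC(=O)OC(C)=O
Why: Lewis-acid-catalysed acetylation of the tertiary alcohol is chosen over amine-promoted acylation because base would enolise C8 and eliminate the C12 oxygen, while ionisation at C12 is disfavoured since the cation would sit next to the enone.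

**Compound list**

1 | (S)-5-(hydroxymethyl)dihydrofuran-2(3H)-one | O=C1CC[C@@H](CO)O1 | starting material
2 | [(2S)-5-oxotetrahydrofuran-2-yl]methyl 4-methylbenzenesulfonate | Cc1ccc(cc1)S(=O)(=O)OC[C@@H]1CCC(=O)O1 | intermediate
3 | methyl 3-[(2S)-oxiran-2-yl]propanoate | COC(=O)CC[C@H]1CO1 | intermediate
4 | 1-heptyne | CCCCCC#C | starting material
5 | lithium hept-1-yn-1-ide | CCCCCC#C[Li] | intermediate (not isolated)
6 | methyl (4S)-4-hydroxydodec-6-ynoate | CCCCCC#CC[C@@H](O)CCC(=O)OC | intermediate (not isolated)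
7 | (5S)-5-(oct-2-yn-1-yl)dihydrofuran-2(3H)-one | CCCCCC#CC[C@@H]1CCC(=O)O1 | intermediate
8 | (5S)-5-[(2Z)-oct-2-en-1-yl]dihydrofuran-2(3H)-one | CCCCC/C=C\C[C@@H]1CCC(=O)O1 | intermediate
9 | (4S,6Z)-4-hydroxy-N-methoxy-N-methyldodec-6-enamide | CCCCC/C=C\C[C@@H](O)CCC(=O)N(C)OC | intermediate
10 | (4S,6Z)-4-[(tert-butyldimethylsilyl)oxy]-N-methoxy-N-methyldodec-6-enamide | CCCCC/C=C\C[C@@H](O[Si](C)(C)C(C)(C)C)CCC(=O)N(C)OC | intermediate
11 | tert-butyl acetate | CC(=O)OC(C)(C)C | starting material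
12 | lithium 1-(tert-butoxy)ethen-1-olate | C=C(O[Li])OC(C)(C)C | intermediate (not isolated)
13 | tert-butyl (6S,8Z)-6-[(tert-butyldimethylsilyl)oxy]-3-oxotetradec-8-enoate | CCCCC/C=C\C[C@@H](O[Si](C)(C)C(C)(C)C)CCC(=O)CC(=O)OC(C)(C)C | intermediate
14 | tert-butyl (6S,8Z)-6-[(tert-butyldimethylsilyl)oxy]-2-diazo-3-oxotetradec-8-enoate | CCCCC/C=C\C[C@@H](O[Si](C)(C)C(C)(C)C)CCC(=O)C(=[N+]=[N-])C(=O)OC(C)(C)C | intermediate
15 | tert-butyl (5S)-5-[(tert-butyldimethylsilyl)oxy]-5-[(2Z)-oct-2-en-1-yl]-2-oxocyclopentane-1-carboxylate (ring C1 = C8 unassigned and enolisable) | CCCCC/C=C\C[C@@]1(O[Si](C)(C)C(C)(C)C)CCC(=O)C1C(=O)OC(C)(C)C | intermediate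
16 | (triphenylphosphoranylidene)acetaldehyde | O=CC=P(c1ccccc1)(c1ccccc1)c1ccccc1 | starting material
17 | (2S)-5-oxotetrahydrofuran-2-carbaldehyde | O=C[C@@H]1CCC(=O)O1 | intermediate (not isolated)
18 | (2E)-3-[(2S)-5-oxotetrahydrofuran-2-yl]prop-2-enal | O=C/C=C/[C@@H]1CCC(=O)O1 | intermediate
19 | (5S)-5-[(1E)-3-hydroxyprop-1-en-1-yl]dihydrofuran-2(3H)-one | OC/C=C/[C@@H]1CCC(=O)O1 | intermediate
20 | (5S)-5-[(1E)-3-[(tert-butyldimethylsilyl)oxy]prop-1-en-1-yl]dihydrofuran-2(3H)-one | CC(C)(C)[Si](C)(C)OC/C=C/[C@@H]1CCC(=O)O1 | intermediate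
21 | sodium (4S,5E)-7-[(tert-butyldimethylsilyl)oxy]-4-hydroxyhept-5-enoate | CC(C)(C)[Si](C)(C)OC/C=C/[C@@H](O)CCC(=O)[O-].[Na+] | intermediate (not isolated)
22 | methyl (4S,5E)-7-[(tert-butyldimethylsilyl)oxy]-4-hydroxyhept-5-enoate | CC(C)(C)[Si](C)(C)OC/C=C/[C@@H](O)CCC(=O)OC | intermediate (not isolated)
23 | methyl (4S,5E)-4-acetoxy-7-[(tert-butyldimethylsilyl)oxy]hept-5-enoate | CC(C)(C)[Si](C)(C)OC/C=C/[C@H](CCC(=O)OC)OC(C)=O | intermediate
24 | methyl (4S,5E)-4-acetoxy-7-bromohept-5-enoate | BrC/C=C/[C@H](CCC(=O)OC)OC(C)=O | intermediate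
25 | tert-butyl (5S)-1-[(2E,4S)-4-acetoxy-7-methoxy-7-oxohept-2-en-1-yl]-5-[(tert-butyldimethylsilyl)oxy]-5-[(2Z)-oct-2-en-1-yl]-2-oxocyclopentane-1-carboxylate (ring C1 = C8 unassigned) | CCCCC/C=C\C[C@@]1(O[Si](C)(C)C(C)(C)C)CCC(=O)C1(C/C=C/[C@H](CCC(=O)OC)OC(C)=O)C(=O)OC(C)(C)C | intermediate
26 | tert-butyl (5R)-1-[(2E,4S)-4-acetoxy-7-methoxy-7-oxohept-2-en-1-yl]-5-[(tert-butyldimethylsilyl)oxy]-5-[(2Z)-oct-2-en-1-yl]-2-[(trimethylsilyl)oxy]cyclopent-2-ene-1-carboxylate | CCCCC/C=C\C[C@@]1(O[Si](C)(C)C(C)(C)C)CC=C(O[Si](C)(C)C)C1(C/C=C/[C@H](CCC(=O)OC)OC(C)=O)C(=O)OC(C)(C)C | intermediate (not isolated)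
27 | tert-butyl (5R)-1-[(2E,4S)-4-acetoxy-7-methoxy-7-oxohept-2-en-1-yl]-5-[(tert-butyldimethylsilyl)oxy]-5-[(2Z)-oct-2-en-1-yl]-2-oxocyclopent-3-ene-1-carboxylate (ring C1 = C8 unassigned) | CCCCC/C=C\C[C@@]1(O[Si](C)(C)C(C)(C)C)C=CC(=O)C1(C/C=C/[C@H](CCC(=O)OC)OC(C)=O)C(=O)OC(C)(C)C | intermediate
28 | (5R)-1-[(2E,4S)-4-acetoxy-7-methoxy-7-oxohept-2-en-1-yl]-5-[(tert-butyldimethylsilyl)oxy]-5-[(2Z)-oct-2-en-1-yl]-2-oxocyclopent-3-ene-1-carboxylic acid | CCCCC/C=C\C[C@@]1(O[Si](C)(C)C(C)(C)C)C=CC(=O)C1(C/C=C/[C@H](CCC(=O)OC)OC(C)=O)C(=O)O | intermediate (not isolated)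
29 | methyl (4S,5E)-4-acetoxy-7-{(5R)-5-[(tert-butyldimethylsilyl)oxy]-2-hydroxy-5-[(2Z)-oct-2-en-1-yl]cyclopenta-1,3-dien-1-yl}hept-5-enoate | CCCCC/C=C\C[C@@]1(O[Si](C)(C)C(C)(C)C)C=CC(O)=C1C/C=C/[C@H](CCC(=O)OC)OC(C)=O | intermediate (not isolated)
30 | methyl (4S,5E)-4-acetoxy-7-[(1R,2R)-2-[(tert-butyldimethylsilyl)oxy]-2-[(2Z)-oct-2-en-1-yl]-5-oxocyclopent-3-en-1-yl]hept-5-enoate | CCCCC/C=C\C[C@@]1(O[Si](C)(C)C(C)(C)C)C=CC(=O)[C@@H]1C/C=C/[C@H](CCC(=O)OC)OC(C)=O | intermediate
31 | methyl (4S,5E)-4-acetoxy-7-[(1R,2R)-2-hydroxy-2-[(2Z)-oct-2-en-1-yl]-5-oxocyclopent-3-en-1-yl]hept-5-enoate | CCCCC/C=C\C[C@@]1(O)C=CC(=O)[C@@H]1C/C=C/[C@H](CCC(=O)OC)OC(C)=O | intermediate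
32 | methyl (4S,5E)-4-acetoxy-7-[(1R,2R)-2-acetoxy-2-[(2Z)-oct-2-en-1-yl]-5-oxocyclopent-3-en-1-yl]hept-5-enoate | CCCCC/C=C\C[C@@]1(OC(C)=O)C=CC(=O)[C@@H]1C/C=C/[C@H](CCC(=O)OC)OC(C)=O | target

**Totals**

Total step count: 19. Longest linear sequence: 14 steps (steps 1–9 and 15–19 from lactone 1); the C1–C7 bromide 24 takes 5 steps (10–14) from the same lactone.

**Steps most likely to fail**

1. Step 9 (key step). Risk: the carbene is diverted to the C14=C15 π-bond (cyclopropanation) or to the allylic C13–H instead of inserting at C12–H. Fallback, setting out from alkynyl lactone 7 and returning at 15: the C14–C15 unit is kept at the alkyne oxidation level through the carbene step. Its linear C13–C14≡C15 array cannot fold back onto C8, and its propargylic C–H bonds are deactivated. Lactone 7 is opened with MeNH(OMe)·HCl and AlMe3 to (4S)-4-hydroxy-N-methoxy-N-methyldodec-6-ynamide F1. Silylation (TBSCl, imidazole) gives (4S)-4-[(tert-butyldimethylsilyl)oxy]-N-methoxy-N-methyldodec-6-ynamide F2. Acylation of enolate 12 gives tert-butyl (6S)-6-[(tert-butyldimethylsilyl)oxy]-3-oxotetradec-8-ynoate F3, and diazo transfer gives tert-butyl (6S)-6-[(tert-butyldimethylsilyl)oxy]-2-diazo-3-oxotetradec-8-ynoate F4. Rh2(OAc)4 in CH2Cl2 should then close tert-butyl (5S)-5-[(tert-butyldimethylsilyl)oxy]-5-(oct-2-yn-1-yl)-2-oxocyclopentane-1-carboxylate F5. Semi-hydrogenation of F5 (H2, Pd/CaCO3 poisoned with Pb(OAc)2, quinoline) gives 15.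

2. Step 15. Risk: O-alkylation of the hindered enolate or SN2′ attack, since the new quaternary C8 is built next to quaternary C12. Fallback, setting out from silyl ether 23 (with 15) and returning at 25: the C7–C8 bond is made by Tsuji–Trost allylation under neutral conditions instead of SN2 alkylation. HF·pyridine in THF converts 23 into methyl (4S,5E)-4-acetoxy-7-hydroxyhept-5-enoate F6. ClCO2Me and pyridine give methyl (4S,5E)-4-acetoxy-7-[(methoxycarbonyl)oxy]hept-5-enoate F7. With Pd(PPh3)4 (zerovalent palladium) in THF at rt the primary carbonate should ionise well before the secondary C4 acetate. The soft enolate of 15 then attacks the less hindered C7 terminus of the allyl complex at carbon, giving 25 with C4 untouched.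

3. Step 17. Risk: protonation of the dienol at C8 from the face that leaves the C7 chain cis to the C13 chain, with acid-catalysed equilibration too slow to correct it. Fallback, setting out from 30 (C8-epimeric material) and returning at 30: C8 is set by kinetic protonation instead of equilibration. LiN(SiMe3)2 in THF at −78 °C converts 30 into lithium (3R)-2-[(2E,4S)-4-acetoxy-7-methoxy-7-oxohept-2-en-1-yl]-3-[(tert-butyldimethylsilyl)oxy]-3-[(2Z)-oct-2-en-1-yl]cyclopenta-1,4-dien-1-olate F8; at this temperature loss of the silyloxy group should be slow. Quenching at −78 °C with 2,6-di-tert-butyl-4-methylphenol should deliver the proton to C8 on the face away from the bulky silyl ether, giving 30 with the C7 chain on the silyloxy side.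

Further compounds
F1 | step 9 | (4S)-4-hydroxy-N-methoxy-N-methyldodec-6-ynamide | CCCCCC#CC[C@@H](O)CCC(=O)N(C)OC
F2 | step 9 | (4S)-4-[(tert-butyldimethylsilyl)oxy]-N-methoxy-N-methyldodec-6-ynamide | CCCCCC#CC[C@@H](O[Si](C)(C)C(C)(C)C)CCC(=O)N(C)OC
F3 | step 9 | tert-butyl (6S)-6-[(tert-butyldimethylsilyl)oxy]-3-oxotetradec-8-ynoate | CCCCCC#CC[C@@H](O[Si](C)(C)C(C)(C)C)CCC(=O)CC(=O)OC(C)(C)C
F4 | step 9 | tert-butyl (6S)-6-[(tert-butyldimethylsilyl)oxy]-2-diazo-3-oxotetradec-8-ynoate | CCCCCC#CC[C@@H](O[Si](C)(C)C(C)(C)C)CCC(=O)C(=[N+]=[N-])C(=O)OC(C)(C)C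
F5 | step 9 | tert-butyl (5S)-5-[(tert-butyldimethylsilyl)oxy]-5-(oct-2-yn-1-yl)-2-oxocyclopentane-1-carboxylate | CCCCCC#CC[C@@]1(O[Si](C)(C)C(C)(C)C)CCC(=O)C1C(=O)OC(C)(C)C
F6 | step 15 | methyl (4S,5E)-4-acetoxy-7-hydroxyhept-5-enoate | OC/C=C/[C@H](CCC(=O)OC)OC(C)=O
F7 | step 15 | methyl (4S,5E)-4-acetoxy-7-[(methoxycarbonyl)oxy]hept-5-enoate | COC(=O)OC/C=C/[C@H](CCC(=O)OC)OC(C)=O
F8 | step 17 | lithium (3R)-2-[(2E,4S)-4-acetoxy-7-methoxy-7-oxohept-2-en-1-yl]-3-[(tert-butyldimethylsilyl)oxy]-3-[(2Z)-oct-2-en-1-yl]cyclopenta-1,4-dien-1-olate | CCCCC/C=C\C[C@@]1(O[Si](C)(C)C(C)(C)C)C=CC(O[Li])=C1C/C=C/[C@H](CCC(=O)OC)OC(C)=O
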